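## Retrosynthetic overview

1. The last bond made is C2(octalin)–CH2 of the two-carbon linker: 9-BBN hydroboration of a 6-vinyl-1,2-dioxane acid, then B-alkyl Suzuki–Miyaura coupling with the enol triflate of the cis-octalin.
2. The feature the plan rests on: in the 1,2-dioxane ring (O1–O2–C3–C4–C5–C6), C6 (CH3 and linker) and C3 (H and propanoic arm) are cis. They are the bridgeheads C1 and C4 of 1,5-dimethyl-2,3-dioxabicyclo[2.2.2]oct-5-ene, made from singlet oxygen and 1,3-dimethylcyclohexa-1,3-diene. Ozone cuts the C5=C6 bridge and leaves CHO on C6 and acetyl on C3.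
3. Arms: the CHO group is masked as its dimethyl acetal; acetyl → isopropenyl → anti-selective hydroboration → CH(CH3)CO2H; the racemate is split as an amine salt; CHO is unmasked and turned into vinyl. The arms are built one after the other so that only one terminal alkene is present whenever 9-BBN is used.
4. Octalin: 2,6-dimethylphenol → 2,6,6-trimethylcyclohexadienone → Diels–Alder with ethylene → resolved bicyclo[2.2.2]octenone → isopropenyl carbinol → anionic oxy-Cope → enolate → triflate.
5. Ring order: the dioxane ring first (step 3, as the bicycle); in the second branch the bicyclo[2.2.2]octene (step 13), then both carbocycles of the octalin together (step 16).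

Key step: step 3

Assumption 1: racemic compounds (5, 7, 8, 10–13, 22) are drawn and named as the enantiomer that is carried on.
Assumption 2: in step 9 whichever enantiomer of 1-phenylethylamine forms the less soluble salt with the drawn acid is used.

## Route

Step 1
Reactants: 1 3-methylcyclohex-2-en-1-one; 2 methylmagnesium bromide
Product: 3 1,3-dimethylcyclohex-2-en-1-ol (racemic)
Conditions: MeMgBr (1.2 equiv), Et2O, 0 °C → rt; water quench
Reagents that add atoms: methylmagnesium bromide C[Mg]Br
Why: Grignard 1,2-addition, since the β,β-disubstituted enone is attacked at the carbonyl carbon and not at the hindered β-carbon; the new centre is removed in step 2.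

Step 2
Reactants: 3 1,3-dimethylcyclohex-2-en-1-ol
Product: 4 1,3-dimethylcyclohexa-1,3-diene
Conditions: p-TsOH·H2O (1 mol%), pentane, reflux with water separator; distillation
Reagents that add atoms: none
Why: Acid-catalysed E1 dehydration of the tertiary allylic alcohol through the allyl cation, with acid equilibration of the diene isomers toward the endocyclic conjugated diene that has two trisubstituted double bonds.

Step 3
Reactants: 4 1,3-dimethylcyclohexa-1,3-diene
Product: 5 rac-(1S,4R)-1,5-dimethyl-2,3-dioxabicyclo[2.2.2]oct-5-ene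
Conditions: O2, tetraphenylporphyrin (0.2 mol%), CH2Cl2, white LEDs, −20 °C
Reagents that add atoms: dioxygen O=O
Why: Photosensitised singlet oxygen adds across C1 and C4 of the diene in a concerted suprafacial [4+2] cycloaddition, the closest known case being the formation of ascaridole from α-terpinene. Both C–O bonds form in this one event and close the six-membered 1,2-dioxane ring as the peroxide bridge of a 2,3-dioxabicyclo[2.2.2]oct-5-ene, a [4+2] closure onto a diene held s-cis by the carbocycle. The two new stereocentres are the bridgeheads C1 (CH3) and C4 (H); their relative configuration is fixed by the suprafacial addition and the bicyclic frame, and because diene and reagent are achiral the product should form as the racemate. The selectivity needed is cycloaddition over the ene reaction at the two allylic methyl groups and the ring CH2 groups; the rigid cisoid diene and the low temperature in an aprotic solvent favour the cycloaddition. Oxygen necessarily bonds to the methyl-bearing terminus and to the CH terminus, which places the methyl group of the C5=C6 bridge next to the CH bridgehead.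

Step 4
Reactants: 5 rac-(1S,4R)-1,5-dimethyl-2,3-dioxabicyclo[2.2.2]oct-5-ene
Product: 7 rac-(3R,6S)-3-acetyl-6-methyl-1,2-dioxane-6-carbaldehyde, via secondary ozonide 6 (not isolated)
Conditions: O3, CH2Cl2, −78 °C; N2 purge; Me2S (5 equiv), −78 °C → rt; used crude
Reagents that add atoms: ozone [O-][O+]=O
Why: Ozonolysis (dipolar cycloaddition, cycloreversion, recombination to the ozonide, reduction by the sulfide) cleaves only the C5=C6 bridge, because the saturated O–O bond reacts with neither ozone nor dimethyl sulfide at these temperatures; both carbonyl carbons stay on the dioxane ring, so the cis relation is kept.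

Step 5
Reactants: 7 rac-(3R,6S)-3-acetyl-6-methyl-1,2-dioxane-6-carbaldehyde
Product: 8 rac-1-[(3R,6S)-6-(dimethoxymethyl)-6-methyl-1,2-dioxan-3-yl]ethan-1-one
Conditions: HC(OMe)3 (3 equiv), MeOH, PPTS (5 mol%), 0 °C → rt
Reagents that add atoms: methanol CO; trimethyl orthoformate COC(OC)OC
Why: Acid-catalysed acetalisation with orthoformate as water scavenger is much faster for the aldehyde than for the α-oxygenated methyl ketone, and it avoids base, which would remove the C3 proton and break the O–O bond.

Step 6
Reactants: 8 rac-1-[(3R,6S)-6-(dimethoxymethyl)-6-methyl-1,2-dioxan-3-yl]ethan-1-one; 9 methyltriphenylphosphonium bromide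
Product: 10 rac-(3R,6S)-6-(dimethoxymethyl)-6-methyl-3-(prop-1-en-2-yl)-1,2-dioxane
Conditions: Ph3PCH3Br (1.5 equiv), KHMDS (1.4 equiv), THF, 0 °C; then 8, −78 → 0 °C
Reagents that add atoms: methyltriphenylphosphonium bromide C[P+](c1ccccc1)(c1ccccc1)c1ccccc1.[Br-]
Why: Wittig methylenation, in which the ylide should add to the methyl ketone at low temperature faster than it removes the tertiary C3–H next to the peroxide (kinetic deprotonation of α-alkoxy ketones prefers the other α-carbon); the acetal has no electrophilic site.

Step 7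
Reactants: 10 rac-(3R,6S)-6-(dimethoxymethyl)-6-methyl-3-(prop-1-en-2-yl)-1,2-dioxane
Product: 12 rac-(2S)-2-[(3R,6S)-6-(dimethoxymethyl)-6-methyl-1,2-dioxan-3-yl]propan-1-ol, via B-alkyl-9-BBN 11 (not isolated)
Conditions: 9-BBN (1.5 equiv), THF, 0 °C → rt; then 30% H2O2, 2 M NaOH, 0 °C
Reagents that add atoms: hydrogen peroxide OO
Why: Anti-Markovnikov hydroboration with 9-BBN and oxidation with retention; the α-methyl centre is set by 1,2-induction from C3, the borane attacking the face anti to ring carbon C4 in the conformer with C3–H eclipsing the double bond and the ring oxygen outside, which is the known anti-selective hydroboration of 1,1-disubstituted allylic ethers and should give (2S) relative to (3R); any syn alcohol is removed by chromatography.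

Step 8
Reactants: 12 rac-(2S)-2-[(3R,6S)-6-(dimethoxymethyl)-6-methyl-1,2-dioxan-3-yl]propan-1-ol
Product: 13 rac-(2R)-2-[(3R,6S)-6-(dimethoxymethyl)-6-methyl-1,2-dioxan-3-yl]propanoic acid
Conditions: TEMPO (0.2 equiv), PhI(OAc)2 (2.2 equiv), MeCN/H2O 1:1, rt
Reagents that add atoms: water O
Why: Oxoammonium (TEMPO) oxidation with PhI(OAc)2 as terminal oxidant takes the primary alcohol through the aldehyde hydrate to the acid under neutral to weakly acidic conditions, so the α-centre, the acetal and the O–O bond should be untouched.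

Step 9
Reactants: 13 rac-(2R)-2-[(3R,6S)-6-(dimethoxymethyl)-6-methyl-1,2-dioxan-3-yl]propanoic acid
Product: 14 1-phenylethylammonium (2R)-2-[(3R,6S)-6-(dimethoxymethyl)-6-methyl-1,2-dioxan-3-yl]propanoate
Conditions: 1-phenylethylamine (1.0 equiv; the enantiomer that crystallises with the (2R)-acid), EtOAc/hexane, crystallisation at 4 °C; recrystallisation to constant rotation
Reagents that add atoms: 1-phenylethylamine CC(N)c1ccccc1
Why: Classical resolution through diastereomeric ammonium carboxylates, where the α-methyl acid forms two salts of different solubility with the enantiopure amine; no bond to a stereocentre is made or broken.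

Step 10
Reactants: 14 1-phenylethylammonium (2R)-2-[(3R,6S)-6-(dimethoxymethyl)-6-methyl-1,2-dioxan-3-yl]propanoate
Product: 15 (2R)-2-[(3R,6S)-6-formyl-6-methyl-1,2-dioxan-3-yl]propanoic acid
Conditions: 2 M aq. HCl/THF 1:2, rt → 40 °C
Reagents that add atoms: water O
Why: Acid hydrolysis of the dimethyl acetal through the oxocarbenium ion frees the aldehyde and at the same time protonates the carboxylate, the amine leaving in the water phase; dialkyl peroxides are stable to aqueous acid and the aldehyde has no α-hydrogen.

Step 11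
Reactants: 15 (2R)-2-[(3R,6S)-6-formyl-6-methyl-1,2-dioxan-3-yl]propanoic acid; 9 methyltriphenylphosphonium bromide
Product: 16 (2R)-2-[(3R,6S)-6-ethenyl-6-methyl-1,2-dioxan-3-yl]propanoic acid
Conditions: KHMDS (2.4 equiv), Ph3PCH3Br (1.4 equiv), THF, −78 → 0 °C; dilute HCl work-up (pH 3)
Reagents that add atoms: methyltriphenylphosphonium bromide C[P+](c1ccccc1)(c1ccccc1)c1ccccc1.[Br-]
Why: Wittig methylenation of a non-enolisable aldehyde, in which the first equivalent of base only forms the potassium carboxylate, which is inert to the ylide and shields the α-centre from deprotonation.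

Step 12
Reactants: 17 2,6-dimethylphenol; 18 iodomethane
Product: 20 2,6,6-trimethylcyclohexa-2,4-dien-1-one, via lithium 2,6-dimethylphenoxide 19 (not isolated)
Conditions: n-BuLi (1.0 equiv), toluene, 0 °C; MeI (3 equiv), 140 °C, sealed vessel; distillation
Reagents that add atoms: iodomethane CI
Why: C-alkylation of an ambident phenoxide, where the lithium phenoxide aggregate in toluene shields oxygen so that methyl iodide attacks an ortho carbon (both are equivalent) and the blocked position cannot rearomatise; the anisole side product is removed by distillation.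

Step 13
Reactants: 20 2,6,6-trimethylcyclohexa-2,4-dien-1-one; 21 ethylene
Product: 22 rac-(1R,4S)-1,3,3-trimethylbicyclo[2.2.2]oct-5-en-2-one
Conditions: ethylene (60 bar), toluene, BHT (cat.), 150 °C, autoclave
Reagents that add atoms: ethylene C=C
Why: Diels–Alder reaction with the dienone as diene (termini C2 and C5), ethylene bridging these carbons to give the bicyclo[2.2.2]octenone with the methyl group on the bridgehead next to the carbonyl group; the dienone dimer should revert at this temperature while the ethylene adduct does not, and the two bridgeheads form together as a racemate.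

Step 14
Reactants: 22 rac-(1R,4S)-1,3,3-trimethylbicyclo[2.2.2]oct-5-en-2-one
Product: 23 (1R,4S)-1,3,3-trimethylbicyclo[2.2.2]oct-5-en-2-one
Conditions: preparative HPLC, cellulose tris(3,5-dimethylphenylcarbamate) stationary phase, hexane/i-PrOH 99:1
Reagents that add atoms: none
Why: Enantiomer separation by chromatography on a polysaccharide carbamate chiral stationary phase, a method suited to rigid bicyclic ketones; no reaction takes place, and the wanted enantiomer is to be assigned by circular dichroism of the n→π* band.

Step 15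
Reactants: 23 (1R,4S)-1,3,3-trimethylbicyclo[2.2.2]oct-5-en-2-one; 24 isopropenylmagnesium bromide
Product: 25 (1R,2S,4S)-1,3,3-trimethyl-2-(prop-1-en-2-yl)bicyclo[2.2.2]oct-5-en-2-ol
Conditions: isopropenylmagnesium bromide (2 equiv), CeCl3 (2 equiv), THF, −78 → 0 °C; water quench
Reagents that add atoms: isopropenylmagnesium bromide CC(=C)[Mg]Br
Why: Cerium-modified Grignard addition to a hindered non-enolisable ketone, the nucleophile entering from the face of the etheno bridge, which is less shielded than the ethano bridge, so that the isopropenyl group ends syn to C5=C6 (2S) as the next step needs.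

Step 16
Reactants: 25 (1R,2S,4S)-1,3,3-trimethyl-2-(prop-1-en-2-yl)bicyclo[2.2.2]oct-5-en-2-ol
Product: 28 (4aR,8aS)-1,1,3,6-tetramethyl-1,4,4a,7,8,8a-hexahydronaphthalen-2-yl trifluoromethanesulfonate, via potassium alkoxide 26 (not isolated), via potassium enolate 27 (not isolated)
Conditions: KH (1.5 equiv), 18-crown-6 (1.5 equiv), THF, 0 °C → rt; then PhNTf2 (1.3 equiv), −78 → 0 °C; aq. NH4Cl
Reagents that add atoms: N-phenylbis(trifluoromethanesulfonimide) O=S(=O)(N(c1ccccc1)S(=O)(=O)C(F)(F)F)C(F)(F)F
Why: Anionic oxy-Cope rearrangement, in which the alkoxide breaks the C1–C2 bond and joins the isopropenyl CH2 to C5 through the boat transition state enforced by the bicycle; this gives only the cis ring fusion (C4a formed on the face fixed by C8a) and a single enolate regioisomer, which PhNTf2 sulfonylates on oxygen to the tetrasubstituted enol triflate.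

Step 17
Reactants: 16 (2R)-2-[(3R,6S)-6-ethenyl-6-methyl-1,2-dioxan-3-yl]propanoic acid; 28 (4aR,8aS)-1,1,3,6-tetramethyl-1,4,4a,7,8,8a-hexahydronaphthalen-2-yl trifluoromethanesulfonate
Product: 30 (2R)-2-[(3R,6R)-6-methyl-6-{2-[(4aR,8aS)-1,1,3,6-tetramethyl-1,4,4a,7,8,8a-hexahydronaphthalen-2-yl]ethyl}-1,2-dioxan-3-yl]propanoic acid (CNP0122760.1), via bis-boryl intermediate 29 (not isolated)
Conditions: 16 (1.3 equiv), 9-BBN (2.3 equiv per 16), THF, 0 °C → rt; then 28, Pd(dppf)Cl2 (10 mol%), AsPh3 (10 mol%), 3 M aq. K3PO4, DMF, rt; citric acid work-up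
Reagents that add atoms: none
Why: Hydroboration and B-alkyl Suzuki–Miyaura coupling, where 9-BBN first turns the acid into an acyloxyborane (H2 is lost and this group is reduced only very slowly) and then adds to the monosubstituted alkene at the terminal carbon; the primary alkyl group is transferred to the alkenylpalladium from the triflate and reductive elimination forms the C(sp3)–C(sp2) bond at room temperature, conditions under which dialkyl peroxides are known to survive palladium-catalysed couplings, and no stereocentre is touched.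

## Compound list

1 | 3-methylcyclohex-2-en-1-one | CC1=CC(=O)CCC1 | starting material
2 | methylmagnesium bromide | C[Mg]Br | starting material
3 | 1,3-dimethylcyclohex-2-en-1-ol (racemic) | CC1=CC(C)(O)CCC1 | intermediate
4 | 1,3-dimethylcyclohexa-1,3-diene | CC1=CC(C)=CCC1 | intermediate
5 | rac-(1S,4R)-1,5-dimethyl-2,3-dioxabicyclo[2.2.2]oct-5-ene | C[C@@]12C=C(C)[C@@H](CC1)OO2 | intermediate
6 | secondary ozonide (1,2,4-trioxolane across C5–C6 of 5; not isolated) | C[C@@]12C3OC(C)(OO3)[C@@H](CC1)OO2 | intermediate
7 | rac-(3R,6S)-3-acetyl-6-methyl-1,2-dioxane-6-carbaldehyde | O=C[C@]1(C)CC[C@H](C(C)=O)OO1 | intermediate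
8 | rac-1-[(3R,6S)-6-(dimethoxymethyl)-6-methyl-1,2-dioxan-3-yl]ethan-1-one | COC(OC)[C@]1(C)CC[C@H](C(C)=O)OO1 | intermediate
9 | methyltriphenylphosphonium bromide | C[P+](c1ccccc1)(c1ccccc1)c1ccccc1.[Br-] | starting material
10 | rac-(3R,6S)-6-(dimethoxymethyl)-6-methyl-3-(prop-1-en-2-yl)-1,2-dioxane | COC(OC)[C@]1(C)CC[C@H](C(C)=C)OO1 | intermediate
11 | B-alkyl-9-BBN from 10 (not isolated) | COC(OC)[C@]1(C)CC[C@H]([C@@H](C)CB2C3CCCC2CCC3)OO1 | intermediate
12 | rac-(2S)-2-[(3R,6S)-6-(dimethoxymethyl)-6-methyl-1,2-dioxan-3-yl]propan-1-ol | COC(OC)[C@]1(C)CC[C@H]([C@@H](C)CO)OO1 | intermediate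
13 | rac-(2R)-2-[(3R,6S)-6-(dimethoxymethyl)-6-methyl-1,2-dioxan-3-yl]propanoic acid | COC(OC)[C@]1(C)CC[C@H]([C@@H](C)C(=O)O)OO1 | intermediate
14 | 1-phenylethylammonium (2R)-2-[(3R,6S)-6-(dimethoxymethyl)-6-methyl-1,2-dioxan-3-yl]propanoate (hand of the amine not drawn, here or in step 9) | COC(OC)[C@]1(C)CC[C@H]([C@@H](C)C(=O)[O-])OO1.CC([NH3+])c1ccccc1 | intermediate
15 | (2R)-2-[(3R,6S)-6-formyl-6-methyl-1,2-dioxan-3-yl]propanoic acid | O=C[C@]1(C)CC[C@H]([C@@H](C)C(=O)O)OO1 | intermediate
16 | (2R)-2-[(3R,6S)-6-ethenyl-6-methyl-1,2-dioxan-3-yl]propanoic acid | C=C[C@]1(C)CC[C@H]([C@@H](C)C(=O)O)OO1 | intermediate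
17 | 2,6-dimethylphenol | Cc1cccc(C)c1O | starting material
18 | iodomethane | CI | starting material
19 | lithium 2,6-dimethylphenoxide (not isolated) | Cc1cccc(C)c1[O-].[Li+] | intermediate
20 | 2,6,6-trimethylcyclohexa-2,4-dien-1-one | CC1=CC=CC(C)(C)C1=O | intermediate
21 | ethylene | C=C | starting material
22 | rac-(1R,4S)-1,3,3-trimethylbicyclo[2.2.2]oct-5-en-2-one | C[C@]12C=C[C@H](CC1)C(C)(C)C2=O | intermediate
23 | (1R,4S)-1,3,3-trimethylbicyclo[2.2.2]oct-5-en-2-one (single enantiomer) | C[C@]12C=C[C@H](CC1)C(C)(C)C2=O | intermediate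
24 | isopropenylmagnesium bromide | CC(=C)[Mg]Br | starting material
25 | (1R,2S,4S)-1,3,3-trimethyl-2-(prop-1-en-2-yl)bicyclo[2.2.2]oct-5-en-2-ol | C[C@]12C=C[C@H](CC1)C(C)(C)[C@@]2(O)C(C)=C | intermediate
26 | potassium alkoxide of 25 (not isolated) | C[C@]12C=C[C@H](CC1)C(C)(C)[C@@]2([O-])C(C)=C.[K+] | intermediate
27 | potassium (4aR,8aS)-1,1,3,6-tetramethyl-1,4,4a,7,8,8a-hexahydronaphthalen-2-olate (not isolated) | CC1=C[C@H]2CC(C)=C([O-])C(C)(C)[C@H]2CC1.[K+] | intermediate
28 | (4aR,8aS)-1,1,3,6-tetramethyl-1,4,4a,7,8,8a-hexahydronaphthalen-2-yl trifluoromethanesulfonate | CC1=C[C@H]2CC(C)=C(OS(=O)(=O)C(F)(F)F)C(C)(C)[C@H]2CC1 | intermediate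
29 | bis-boryl intermediate: B-alkyl-9-BBN of 16 with the acid as its O-(9-BBN) derivative (not isolated) | C1CCC2CCCC1B2CC[C@]3(C)CC[C@H]([C@@H](C)C(=O)OB4C5CCCC4CCC5)OO3 | intermediate
30 | (2R)-2-[(3R,6R)-6-methyl-6-{2-[(4aR,8aS)-1,1,3,6-tetramethyl-1,4,4a,7,8,8a-hexahydronaphthalen-2-yl]ethyl}-1,2-dioxan-3-yl]propanoic acid | CC1=C[C@H]2CC(C)=C(CC[C@]3(C)CC[C@H]([C@@H](C)C(=O)O)OO3)C(C)(C)[C@H]2CC1 | target

## Step count and risks

Total step count: 17. Longest linear sequence: 12 steps (steps 1–11, then step 17); the octalin branch is steps 12–16.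

**Step 17 (hydroboration and coupling).** The alkenylpalladium formed from 28 is flanked by a quaternary carbon and a methyl-bearing carbon. Transfer of the alkyl group from boron may therefore be slower than protodeboronation of 29, or than attack of Pd(0) on the O–O bond. The fallback sets out from 16 and 28 and joins them by a Heck reaction (Pd(OAc)2, n-Bu4NCl, KOAc, DMF, 60 °C). The unhindered vinyl group inserts into the Pd–C bond, and β-hydride elimination is possible only toward the former CH. This should give (2R)-2-[(3R,6S)-6-methyl-6-{(E)-2-[(4aR,8aS)-1,1,3,6-tetramethyl-1,4,4a,7,8,8a-hexahydronaphthalen-2-yl]ethenyl}-1,2-dioxan-3-yl]propanoic acid F1. Diimide (potassium azodicarboxylate, AcOH, MeOH, 0 °C → rt) then saturates the 1,2-disubstituted double bond; the tri- and tetrasubstituted ring alkenes and the peroxide are left, and the route is rejoined at 30.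

**Step 6 (methylenation of the ketone).** The ylide may act as a base at C3 instead of adding to the carbonyl group. Loss of that proton is coupled to O–O cleavage (Kornblum–DeLaMare fragmentation) and would destroy the ring. The fallback sets out from 8 and uses a Peterson olefination in two operations. Me3SiCH2Li/CeCl3 (THF, −78 °C) adds as a weakly basic organocerium reagent to give rac-2-[(3R,6S)-6-(dimethoxymethyl)-6-methyl-1,2-dioxan-3-yl]-1-(trimethylsilyl)propan-2-ol F2. KH (THF, 0 °C) then effects syn-elimination of the silanolate from the potassium alkoxide, which no longer has an acidifying carbonyl group next to C3, and the route is rejoined at 10.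

**Step 9 (salt resolution).** The two diastereomeric salts may oil out or co-crystallise, so that no enrichment is reached. The fallback sets out from 13 and separates covalent diastereomers instead. PivCl/Et3N (THF, −20 °C) gives the mixed pivalic anhydride F3. (S)-4-Benzyl-1,3-oxazolidin-2-one with LiCl (rt) then gives two N-acyl oxazolidinones, which are separated on silica gel: the wanted (2R,3R,6S) imide F4 and its (2S,3S,6R) diastereomer F5. LiOH/H2O2 (THF/H2O, 0 °C) on F4 releases the enantiopure (2R)-2-[(3R,6S)-6-(dimethoxymethyl)-6-methyl-1,2-dioxan-3-yl]propanoic acid F6. F6 enters step 10 in place of 14, and the route is rejoined at 15.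

## Further compounds

F1 | step 17 | (2R)-2-[(3R,6S)-6-methyl-6-{(E)-2-[(4aR,8aS)-1,1,3,6-tetramethyl-1,4,4a,7,8,8a-hexahydronaphthalen-2-yl]ethenyl}-1,2-dioxan-3-yl]propanoic acid | CC1=C[C@H]2CC(C)=C(/C=C/[C@]3(C)CC[C@H]([C@@H](C)C(=O)O)OO3)C(C)(C)[C@H]2CC1
F2 | step 6 | rac-2-[(3R,6S)-6-(dimethoxymethyl)-6-methyl-1,2-dioxan-3-yl]-1-(trimethylsilyl)propan-2-ol (carbinol epimers) | COC(OC)[C@]1(C)CC[C@H](C(C)(O)C[Si](C)(C)C)OO1
F3 | step 9 | rac-(2R)-2-[(3R,6S)-6-(dimethoxymethyl)-6-methyl-1,2-dioxan-3-yl]propanoic pivalic anhydride | COC(OC)[C@]1(C)CC[C@H]([C@@H](C)C(=O)OC(=O)C(C)(C)C)OO1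
F4 | step 9 | (4S)-4-benzyl-3-{(2R)-2-[(3R,6S)-6-(dimethoxymethyl)-6-methyl-1,2-dioxan-3-yl]propanoyl}-1,3-oxazolidin-2-one | COC(OC)[C@]1(C)CC[C@H]([C@@H](C)C(=O)N2[C@@H](Cc3ccccc3)COC2=O)OO1
F5 | step 9 | (4S)-4-benzyl-3-{(2S)-2-[(3S,6R)-6-(dimethoxymethyl)-6-methyl-1,2-dioxan-3-yl]propanoyl}-1,3-oxazolidin-2-one | COC(OC)[C@@]1(C)CC[C@@H]([C@H](C)C(=O)N2[C@@H](Cc3ccccc3)COC2=O)OO1
F6 | step 9 | (2R)-2-[(3R,6S)-6-(dimethoxymethyl)-6-methyl-1,2-dioxan-3-yl]propanoic acid (single enantiomer) | COC(OC)[C@]1(C)CC[C@H]([C@@H](C)C(=O)O)OO1
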